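**Assumption (one line):** the auxiliary and enzyme enantiomers named below (Evans (S)-benzyl, lipase preference) are taken to deliver the depicted enantiomer; for Me-CBS, the sense of induction at C2 and at C9 is to be established on the first run. "β" means the face carrying the C1 methyl, and briarane numbering is used throughout.

## Retrosynthetic overview
1. The target comes from global desilylation of macrocycle 40. The 10-membered ring is closed last by a proposed new Ru ring-closing metathesis between the C7 vinyl group and the 1,1-disubstituted C5=CH2 of a cis-dienyl chain.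
2. The γ-lactone (C7/C8/C17/C19) is built before that ring closure, by an intramolecular Reformatsky aldol lactonisation onto a C8 ketone flanked by C7 and C9 oxygens. The ketone comes from a dithiane linchpin, with C7 set by lipase resolution and C9 by CBS reduction.
3. The cyclohexane ring, including the C1 quaternary centre and C10/C11, comes from an exo-selective Diels–Alder reaction between a 2-silyloxydiene and an α-methyl enoyl imide. Saegusa oxidation, Luche reduction, acetylation and epoxidation then give the 12-OAc and 13,14-epoxide.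
4. C2 is set by ynone CBS reduction. The enyne is reduced to the Z-diene (Zn(Cu/Ag)) just before RCM.
5. Ring order: cyclohexene (Diels–Alder), then epoxide, then γ-lactone, then 10-membered ring (RCM).

## Route

**Step 1**
Reactants: 1 pent-1-en-3-one
Product: 2 (Z)-3-(trimethylsilyloxy)penta-1,3-diene (Me trans to vinyl, i.e. an "E-diene" with outside Me)
Conditions: TMSOTf, Et3N, CH2Cl2, 0 °C
Reagents that add atoms: TMSOTf, C[Si](C)(C)OS(=O)(=O)C(F)(F)F
Why: Thermodynamic O-silylation of the ethyl ketone gives the Z-silyl enol ether, which sets the outside methyl (C11 Me) of the diene.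

**Step 2**
Reactants: 3 TBSOCH2CHO; 4 triethyl 2-phosphonopropionate
Product: 5 ethyl (E)-4-(TBSO)-2-methylbut-2-enoate
Conditions: NaH, THF, 0 °C → rt
Reagents that add atoms: none
Why: Horner–Wadsworth–Emmons olefination is E-selective, so the ester (future C2) is trans to CH2OTBS (future C9) and the methyl is cis to it.

**Step 3**
Reactants: 5
Product: 6 (E)-4-(TBSO)-2-methylbut-2-enoic acid
Conditions: LiOH, THF/H2O, 0 °C
Reagents that add atoms: LiOH, [Li+].[OH-]
Why: Saponification of the unhindered ethyl ester; the TBS ether and the alkene geometry are untouched.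

**Step 4**
Reactants: 6; 7 (S)-4-benzyloxazolidin-2-one
Product: 8 N-[(E)-4-TBSO-2-methylbut-2-enoyl]-(S)-4-benzyloxazolidin-2-one
Conditions: PivCl, Et3N, THF, 0 °C; then 7, LiCl, rt
Reagents that add atoms: none
Why: Mixed-anhydride N-acylation attaches the Evans auxiliary, which will control the Diels–Alder face.

**Step 5**
Reactants: 2; 8
Product: 9 Diels–Alder silyl-enol-ether adduct (C1-Me, C10-CH2OTBS and C11-Me all β; C2 imide α; C12(OTMS)=C13)
Conditions: Me2AlCl, CH2Cl2, –78 → –20 °C
Reagents that add atoms: none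
Why: Lewis-acid Diels–Alder of the chelated s-cis imide; the 2-siloxy donor gives the "para" regiochemistry (imide-bearing C1 bonds to C14). The benzyl group blocks one face, and the exo transition state with the E-dienophile and E-diene places C1-Me, C9 and C11-Me cis and C2 trans to C9 (this C11 relation is the step's main risk).

**Step 6**
Reactants: 9
Product: 10 cyclohexenone (C12=O, C13=C14)
Conditions: Pd(OAc)2, MeCN, rt
Reagents that add atoms: none
Why: Ito–Saegusa oxidation of the silyl enol ether gives the enone directly; the C1/C10/C11 stereocentres are not touched.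

**Step 7**
Reactants: 10
Product: 11 allylic alcohol (12-OH β, cis to 11-Me)
Conditions: NaBH4, CeCl3·7H2O, MeOH, –78 °C
Reagents that add atoms: none (H only)
Why: Luche 1,2-reduction; hydride enters from the α face, anti to the C11 methyl, so the new OH is cis to it.

**Step 8**
Reactants: 11
Product: 12 12-acetate
Conditions: Ac2O, DMAP, Et3N, CH2Cl2, 0 °C
Reagents that add atoms: acetic anhydride, CC(=O)OC(C)=O
Why: Ordinary acylation installs the C12 acetate with retention of configuration.

**Step 9**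
Reactants: 12
Product: 13 13α,14α-epoxide
Conditions: mCPBA, NaHCO3, CH2Cl2, 0 °C
Reagents that add atoms: mCPBA, OOC(=O)c1cccc(Cl)c1
Why: Prilezhaev epoxidation; the peracid attacks the α face, anti to the pseudo-axial C1-Me and C12-OAc, so the epoxide is trans to the acetate as in the target.

**Step 10**
Reactants: 13
Product: 14 Weinreb amide (imide replaced by C(=O)N(Me)OMe; auxiliary 7 recovered)
Conditions: MeONHMe·HCl, i-PrMgCl, THF, –20 → 0 °C
Reagents that add atoms: N,O-dimethylhydroxylamine, CNOC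
Why: Magnesium-amide transamidation of the imide under conditions the epoxide and acetate tolerate.

**Step 11**
Reactants: 15 2-bromoprop-2-en-1-ol
Product: 16 2-bromoallyl TBDPS ether
Conditions: TBDPSCl, imidazole, DMF, rt
Reagents that add atoms: TBDPSCl, CC(C)(C)[Si](c1ccccc1)(c1ccccc1)Cl
Why: Standard silylation of the primary alcohol (C16 oxygen).

**Step 12**
Reactants: 16; 17 trimethylsilylacetylene
Product: 18 2-(TBDPSOCH2)-1-buten-3-yne, TMS-protected
Conditions: Pd(PPh3)2Cl2, CuI, Et3N, THF, 50 °C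
Reagents that add atoms: none
Why: Sonogashira coupling of the vinyl bromide with the alkyne.

**Step 13**
Reactants: 18
Product: 19 terminal enyne HC≡C–C(=CH2)CH2OTBDPS
Conditions: K2CO3, MeOH, rt
Reagents that add atoms: none
Why: Mild C–Si methanolysis removes the TMS group.

**Step 14**
Reactants: 14; 19
Product: 20 ynone (C2 ketone; C3≡C4–C5(=CH2)–C16H2OTBDPS)
Conditions: n-BuLi, THF, –78 °C; then 14, –78 → 0 °C
Reagents that add atoms: none
Why: Weinreb ketone synthesis; the stable chelated intermediate prevents over-addition, and the small acetylide reaches the neopentyl amide.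

**Step 15**
Reactants: 20
Product: 21 (2S)-propargylic alcohol
Conditions: Me-CBS (30 mol%) of the handedness that delivers 2S, BH3·SMe2, THF, –20 °C
Reagents that add atoms: none (H only)
Why: Corey–Bakshi–Shibata reduction of an ynone whose two sides differ strongly in size (sp carbon versus quaternary alkyl); catalyst control sets C2.

**Step 16**
Reactants: 21
Product: 22 C2-OTIPS ether
Conditions: TIPSOTf, 2,6-lutidine, CH2Cl2, –78 → 0 °C
Reagents that add atoms: TIPSOTf, CC(C)[Si](C(C)C)(C(C)C)OS(=O)(=O)C(F)(F)F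
Why: A silyl triflate is needed to protect the hindered secondary alcohol; TIPS is orthogonal to the primary TBS group removed next.

**Step 17**
Reactants: 22
Product: 23 primary alcohol (C9 CH2OH)
Conditions: HF·pyridine, pyridine, THF, 0 °C
Reagents that add atoms: none
Why: Buffered HF removes the primary TBS group selectively over TIPS and TBDPS, leaving the acetate and epoxide intact.

**Step 18**
Reactants: 23
Product: 24 aldehyde (C9 CHO on C10)
Conditions: DMP, NaHCO3, CH2Cl2, rt
Reagents that add atoms: none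
Why: Dess–Martin oxidation under buffered conditions to limit epimerisation at C10.

**Step 19**
Reactants: 25 1,3-dithiane; 26 acrolein
Product: 27 (±)-1-(1,3-dithian-2-yl)prop-2-en-1-ol
Conditions: n-BuLi, THF, –30 °C; then acrolein, –78 °C
Reagents that add atoms: none
Why: Corey–Seebach 1,2-addition builds the C8 dithiane and C7 vinyl carbinol.

**Step 20**
Reactants: 27
Product: 28 (S)-1-(1,3-dithian-2-yl)prop-2-en-1-ol
Conditions: Amano lipase PS, vinyl acetate, hexane/MTBE, 30 °C (stop at ~50% conversion)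
Reagents that add atoms: none (the acetylated R-enantiomer is discarded)
Why: Lipase kinetic resolution acylates the (R)-carbinol fastest, leaving the (S)-alcohol, which sets C7.

**Step 21**
Reactants: 28
Product: 29 (S)-TES ether
Conditions: TESCl, imidazole, DMF, 0 °C
Reagents that add atoms: TESCl, CC[Si](Cl)(CC)CC
Why: Protects the C7 oxygen with a group removable later without touching TIPS or TBDPS.

**Step 22**
Reactants: 24; 29
Product: 30 dithiane–carbinol adduct (C9 epimeric mixture)
Conditions: 29, n-BuLi, THF, –40 °C; then 24, –78 °C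
Reagents that add atoms: none
Why: Smith-type dithiane linchpin coupling joins C8 to C9; the C9 centre is deliberately made unselectively and corrected in Steps 23–24.

**Step 23**
Reactants: 30
Product: 31 C9 ketone
Conditions: DMP, NaHCO3, CH2Cl2, rt
Reagents that add atoms: none
Why: Oxidation destroys the unwanted C9 stereochemistry so that it can be re-set with reagent control.

**Step 24**
Reactants: 31
Product: 32 (9R)-alcohol
Conditions: Me-CBS (30 mol%) of the handedness that delivers 9R, BH3·SMe2, THF, –20 °C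
Reagents that add atoms: none (H only)
Why: CBS reduction under catalyst control sets C9 (R).

**Step 25**
Reactants: 32
Product: 33 C9 acetate
Conditions: Ac2O, DMAP, pyridine, CH2Cl2, rt
Reagents that add atoms: acetic anhydride, CC(=O)OC(C)=O
Why: Installs the C9 acetate of the target.

**Step 26**
Reactants: 33
Product: 34 C8 ketone (α-silyloxy, α′-acetoxy)
Conditions: DMP, MeCN/H2O (9:1), NaHCO3, rt
Reagents that add atoms: water, O
Why: Oxidative hydrolysis of the dithiane, under conditions that leave the enyne, epoxide, acetates and silyl ethers alone.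

**Step 27**
Reactants: 34
Product: 35 C7 alcohol
Conditions: PPTS, MeOH, 0 °C → rt
Reagents that add atoms: none
Why: Mild acidic methanolysis cleaves the TES ether selectively, freeing C7–OH for acylation.

**Step 28**
Reactants: 35; 36 2-bromopropionyl bromide
Product: 37 C7 2-bromopropionate (CHBr epimeric mixture)
Conditions: pyridine, DMAP (cat.), CH2Cl2, 0 °C
Reagents that add atoms: none
Why: Acylation; the bromide stereocentre is irrelevant because it becomes a planar zinc enolate.

**Step 29**
Reactants: 37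
Product: 38 γ-lactone with 8-OH and 17-Me
Conditions: Zn dust, TMSCl (cat.), THF, 40 °C
Reagents that add atoms: none
Why: Intramolecular Reformatsky aldol lactonisation forms C8–C17 and sets C8 and C17. The C7 vinyl and C9 branch end up trans on the five-membered ring, and the C17 methyl ends up anti to C9 (cis to the 8-OH), as in the target.

**Step 30**
Reactants: 38
Product: 39 cis-dienyl precursor (C3=C4 Z; C5=CH2; C6 vinyl)
Conditions: Zn, Cu(OAc)2·H2O, AgNO3, MeOH/H2O, rt
Reagents that add atoms: none (H only)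
Why: Boland Zn(Cu/Ag) semi-reduction of the enyne gives the Z-alkene selectively and leaves the vinyl group, acetates, epoxide and silyl ethers untouched.

**Step 31**
Reactants: 39
Product: 40 ten-membered macrocycle with C5=C6 (ring-cis) and C3=C4 (Z)
Conditions: Hoveyda–Grubbs II (20 mol%), 1,4-benzoquinone (30 mol%), toluene (1 mM), 80 °C
Reagents that add atoms: none (ethylene is lost)
Why: Ring-closing metathesis forms the C5=C6 bond and closes the 10-membered ring. Proposed new method: a Ru methylidene first reacts at the unhindered C7 vinyl group; the resulting alkylidene is captured intramolecularly by the 1,1-disubstituted diene terminus C5=CH2, and ethylene loss drives the ring closure. The already-cis C3=C4 alkene and the lactone pre-organise the ends, and ring strain forces the ring-cis (target) C5=C6 geometry. The closest known reaction type is macrocyclic RCM forming trisubstituted alkenes (and diene–ene RCM), but closure of a 10-membered ring that contains a cis-1,3-diene, a trisubstituted alkene and a free tertiary alcohol has not been shown.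

**Step 32**
Reactants: 40
Product: 41 target
Conditions: TBAF, AcOH (1:1), THF, 0 °C → rt
Reagents that add atoms: none
Why: Buffered fluoride removes the TIPS (C2) and TBDPS (C16) groups; the AcOH buffer suppresses acetate migration and retro-aldol at the β-hydroxy lactone.

## Compound list
Configuration at the ring stereocentres is carried in each SMILES. All stereo-defined intermediates are enantiopure. Compounds 27 and 30 are the racemic and C9-epimeric mixtures the route calls for, and 37 is a mixture at the CHBr carbon.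

| # | name | SMILES | role |
|---|---|---|---|
| 1 | pent-1-en-3-one | C=CC(=O)CC | starting material |
| 2 | (Z)-3-(trimethylsilyloxy)penta-1,3-diene | C=C/C(=C/C)O[Si](C)(C)C | intermediate |
| 3 | 2-(TBSO)acetaldehyde | CC(C)(C)[Si](C)(C)OCC=O | starting material |
| 4 | triethyl 2-phosphonopropionate | CCOC(=O)C(C)P(=O)(OCC)OCC | starting material |
| 5 | ethyl (E)-4-TBSO-2-methylbut-2-enoate | CCOC(=O)/C(C)=C/CO[Si](C)(C)C(C)(C)C | intermediate |
| 6 | (E)-4-TBSO-2-methylbut-2-enoic acid | OC(=O)/C(C)=C/CO[Si](C)(C)C(C)(C)C | intermediate |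
| 7 | (S)-4-benzyloxazolidin-2-one | C1[C@@H](NC(=O)O1)Cc1ccccc1 | starting material |
| 8 | N-enoyl oxazolidinone | O=C(N1[C@@H](Cc2ccccc2)COC1=O)/C(C)=C/CO[Si](C)(C)C(C)(C)C | intermediate |
| 9 | Diels–Alder silyl enol ether adduct | C[C@]1(C(=O)N2[C@@H](Cc3ccccc3)COC2=O)CC=C(O[Si](C)(C)C)[C@H](C)[C@@H]1CO[Si](C)(C)C(C)(C)C | intermediate |
| 10 | cyclohexenone imide | C[C@]1(C(=O)N2[C@@H](Cc3ccccc3)COC2=O)C=CC(=O)[C@H](C)[C@@H]1CO[Si](C)(C)C(C)(C)C | intermediate |
| 11 | allylic alcohol imide | C[C@]1(C(=O)N2[C@@H](Cc3ccccc3)COC2=O)C=C[C@H](O)[C@H](C)[C@@H]1CO[Si](C)(C)C(C)(C)C | intermediate |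
| 12 | acetate imide | C[C@]1(C(=O)N2[C@@H](Cc3ccccc3)COC2=O)C=C[C@H](OC(C)=O)[C@H](C)[C@@H]1CO[Si](C)(C)C(C)(C)C | intermediate |
| 13 | epoxy acetate imide | C[C@]1(C(=O)N2[C@@H](Cc3ccccc3)COC2=O)[C@H]3O[C@H]3[C@H](OC(C)=O)[C@H](C)[C@@H]1CO[Si](C)(C)C(C)(C)C | intermediate |
| 14 | epoxy acetate Weinreb amide | C[C@]1(C(=O)N(C)OC)[C@H]3O[C@H]3[C@H](OC(C)=O)[C@H](C)[C@@H]1CO[Si](C)(C)C(C)(C)C | intermediate |
| 15 | 2-bromoprop-2-en-1-ol | C=C(Br)CO | starting material |
| 16 | 2-bromoallyl TBDPS ether | C=C(Br)CO[Si](c1ccccc1)(c1ccccc1)C(C)(C)C | intermediate |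
| 17 | trimethylsilylacetylene | C[Si](C)(C)C#C | starting material |
| 18 | TMS-enyne | C=C(C#C[Si](C)(C)C)CO[Si](c1ccccc1)(c1ccccc1)C(C)(C)C | intermediate |
| 19 | terminal enyne | C=C(C#C)CO[Si](c1ccccc1)(c1ccccc1)C(C)(C)C | intermediate |
| 20 | ynone | C[C@]1(C(=O)C#CC(=C)CO[Si](c2ccccc2)(c2ccccc2)C(C)(C)C)[C@H]3O[C@H]3[C@H](OC(C)=O)[C@H](C)[C@@H]1CO[Si](C)(C)C(C)(C)C | intermediate |
| 21 | (2S)-propargylic alcohol | C[C@]1([C@@H](O)C#CC(=C)CO[Si](c2ccccc2)(c2ccccc2)C(C)(C)C)[C@H]3O[C@H]3[C@H](OC(C)=O)[C@H](C)[C@@H]1CO[Si](C)(C)C(C)(C)C | intermediate |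
| 22 | C2-OTIPS ether | C[C@]1([C@@H](O[Si](C(C)C)(C(C)C)C(C)C)C#CC(=C)CO[Si](c2ccccc2)(c2ccccc2)C(C)(C)C)[C@H]3O[C@H]3[C@H](OC(C)=O)[C@H](C)[C@@H]1CO[Si](C)(C)C(C)(C)C | intermediate |
| 23 | primary alcohol | C[C@]1([C@@H](O[Si](C(C)C)(C(C)C)C(C)C)C#CC(=C)CO[Si](c2ccccc2)(c2ccccc2)C(C)(C)C)[C@H]3O[C@H]3[C@H](OC(C)=O)[C@H](C)[C@@H]1CO | intermediate |
| 24 | C9 aldehyde | C[C@]1([C@@H](O[Si](C(C)C)(C(C)C)C(C)C)C#CC(=C)CO[Si](c2ccccc2)(c2ccccc2)C(C)(C)C)[C@H]3O[C@H]3[C@H](OC(C)=O)[C@H](C)[C@@H]1C=O | intermediate |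
| 25 | 1,3-dithiane | C1CSCSC1 | starting material |
| 26 | acrolein | C=CC=O | starting material |
| 27 | (±)-1-(1,3-dithian-2-yl)prop-2-en-1-ol | C=CC(O)C1SCCCS1 | intermediate |
| 28 | (S)-1-(1,3-dithian-2-yl)prop-2-en-1-ol | C=C[C@H](O)C1SCCCS1 | intermediate |
| 29 | (S)-TES ether | C=C[C@H](O[Si](CC)(CC)CC)C1SCCCS1 | intermediate |
| 30 | dithiane–carbinol adduct (C9 epimers) | C[C@]1([C@@H](O[Si](C(C)C)(C(C)C)C(C)C)C#CC(=C)CO[Si](c2ccccc2)(c2ccccc2)C(C)(C)C)[C@H]3O[C@H]3[C@H](OC(C)=O)[C@H](C)[C@@H]1C(O)C4(SCCCS4)[C@@H](O[Si](CC)(CC)CC)C=C | intermediate |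
| 31 | C9 ketone | C[C@]1([C@@H](O[Si](C(C)C)(C(C)C)C(C)C)C#CC(=C)CO[Si](c2ccccc2)(c2ccccc2)C(C)(C)C)[C@H]3O[C@H]3[C@H](OC(C)=O)[C@H](C)[C@@H]1C(=O)C4(SCCCS4)[C@@H](O[Si](CC)(CC)CC)C=C | intermediate |
| 32 | (9R)-alcohol | C[C@]1([C@@H](O[Si](C(C)C)(C(C)C)C(C)C)C#CC(=C)CO[Si](c2ccccc2)(c2ccccc2)C(C)(C)C)[C@H]3O[C@H]3[C@H](OC(C)=O)[C@H](C)[C@@H]1[C@@H](O)C4(SCCCS4)[C@@H](O[Si](CC)(CC)CC)C=C | intermediate |
| 33 | C9 acetate | C[C@]1([C@@H](O[Si](C(C)C)(C(C)C)C(C)C)C#CC(=C)CO[Si](c2ccccc2)(c2ccccc2)C(C)(C)C)[C@H]3O[C@H]3[C@H](OC(C)=O)[C@H](C)[C@@H]1[C@@H](OC(C)=O)C4(SCCCS4)[C@@H](O[Si](CC)(CC)CC)C=C | intermediate |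
| 34 | C8 ketone | C[C@]1([C@@H](O[Si](C(C)C)(C(C)C)C(C)C)C#CC(=C)CO[Si](c2ccccc2)(c2ccccc2)C(C)(C)C)[C@H]3O[C@H]3[C@H](OC(C)=O)[C@H](C)[C@@H]1[C@@H](OC(C)=O)C(=O)[C@@H](O[Si](CC)(CC)CC)C=C | intermediate |
| 35 | C7 alcohol | C[C@]1([C@@H](O[Si](C(C)C)(C(C)C)C(C)C)C#CC(=C)CO[Si](c2ccccc2)(c2ccccc2)C(C)(C)C)[C@H]3O[C@H]3[C@H](OC(C)=O)[C@H](C)[C@@H]1[C@@H](OC(C)=O)C(=O)[C@@H](O)C=C | intermediate |
| 36 | 2-bromopropionyl bromide | CC(Br)C(=O)Br | starting material |
| 37 | C7 2-bromopropionate | C[C@]1([C@@H](O[Si](C(C)C)(C(C)C)C(C)C)C#CC(=C)CO[Si](c2ccccc2)(c2ccccc2)C(C)(C)C)[C@H]3O[C@H]3[C@H](OC(C)=O)[C@H](C)[C@@H]1[C@@H](OC(C)=O)C(=O)[C@@H](OC(=O)C(C)Br)C=C | intermediate |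
| 38 | γ-lactone (8-OH, 17-Me) | C[C@]1([C@@H](O[Si](C(C)C)(C(C)C)C(C)C)C#CC(=C)CO[Si](c2ccccc2)(c2ccccc2)C(C)(C)C)[C@H]3O[C@H]3[C@H](OC(C)=O)[C@H](C)[C@@H]1[C@@H](OC(C)=O)[C@@]4(O)[C@H](C=C)OC(=O)[C@@H]4C | intermediate |
| 39 | cis-dienyl RCM precursor | C[C@]1([C@@H](O[Si](C(C)C)(C(C)C)C(C)C)/C=C\C(=C)CO[Si](c2ccccc2)(c2ccccc2)C(C)(C)C)[C@H]3O[C@H]3[C@H](OC(C)=O)[C@H](C)[C@@H]1[C@@H](OC(C)=O)[C@@]4(O)[C@H](C=C)OC(=O)[C@@H]4C | intermediate |
| 40 | bis-silyl macrocycle | CC(=O)O[C@@H]1[C@H](C)[C@@H]2[C@@H](OC(C)=O)[C@@]3(O)[C@H](/C=C(CO[Si](c4ccccc4)(c4ccccc4)C(C)(C)C)\C=C/[C@H](O[Si](C(C)C)(C(C)C)C(C)C)[C@@]2(C)[C@H]2O[C@@H]12)OC(=O)[C@@H]3C | intermediate |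
| 41 | target | CC(=O)O[C@@H]1[C@H](C)[C@@H]2[C@@H](OC(C)=O)[C@@]3(O)[C@H](/C=C(CO)\C=C/[C@H](O)[C@@]2(C)[C@H]2O[C@@H]12)OC(=O)[C@@H]3C | target |

## Totals
- Total steps: 32.
- Longest linear sequence: 25 steps (3 → 5 → 6 → 8 → 9 → 10 → 11 → 12 → 13 → 14 → 20 → 21 → 22 → 23 → 24 → 30 → 31 → 32 → 33 → 34 → 35 → 37 → 38 → 39 → 40 → 41, counted by the steps that consume each compound).

**Three steps most likely to fail**
1. **Step 31 (proposed new RCM).** The crowded 10-membered ring closure may give dimers, stall at the diene, or isomerise the double bonds.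
   Fallback (known chemistry, different approach): close the ring at C2–C3 instead, by a macrocyclic intramolecular Nozaki–Hiyama–Kishi coupling (CrCl2, cat. NiCl2) of a (Z)-vinyl iodide with the C2 aldehyde. The C5=C6 diene is made beforehand by Stille coupling, and C2 is corrected afterwards by oxidation and CBS reduction.
2. **Step 5 (Diels–Alder).** The exo/endo ratio that sets the cis C11-Me/C10 relationship is uncertain, and the C1 quaternary centre depends on it.
   Fallback: build ring A by Hayashi–Jørgensen organocatalytic Michael addition of propanal to a nitroalkene (syn adduct, which becomes the cis Me/C9 pair), then vinyl-Grignard addition and RCM to close the cyclohexene.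
3. **Step 29 (Reformatsky lactonisation).** The C8/C17 configurations depend on the conformation of the zinc chelate, and C7 may epimerise.
   Fallback: replace the one-pot lactonisation by Mukaiyama aldol addition of the silyl ketene acetal of methyl propionate to the C8 ketone (TiCl4), then acid-catalysed lactonisation of the C7 alcohol, separating the C8/C17 epimers.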